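**Strategy.** The dihydrofuran ring (O1, C2, C3, C3a, C7a) bears at C3 both the aryl carbon C3a and the ester carbonyl, cis to the C2 aryl group. That pattern is what a Wolff ring contraction of a 3-diazoflavan-4-one gives: the aryl carbon shifts from C4 to C3, C4 leaves the pyranone ring as a ketene carbon, the free 5-OH of a protected shikimate captures it as the ester, and enol protonation anti to the C2 aryl sets the cis C3 centre. The precursor is an (S)-flavanone-derived diazo ketone (C2 from an enantioselective arylboronic acid addition to a chromone) carrying Br where the propenoate is later attached by Heck coupling.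

Key step: step 9

Remark 1: the SMILES is read as drawn, which makes the dihydrobenzofuran 2,3-cis (2S,3R) and the alcohol part natural (3R,4S,5R)-shikimic acid acylated at O-5.
Remark 2: (R)-t-BuPyOx is taken as the ligand enantiomer that delivers the (2S)-flavanone, by analogy with the sense of induction on β-substituted cycloalkenones; the mirror-image ligand is used if the sense is the other.

**Route**

Step 1
Reactants: 1 4-bromocatechol
Product: 2 4-bromo-1,2-bis(methoxymethoxy)benzene
Conditions: MOMCl, i-Pr2NEt, CH2Cl2, 0 °C → rt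
Reagents that add atoms: chloromethyl methyl ether (MOMCl), COCCl
Why: Double O-alkylation of the phenols (MOM protection) gives one building block that serves both aryl halves and carries an ortho-directing, acid-labile group.

Step 2
Reactants: 2 4-bromo-1,2-bis(methoxymethoxy)benzene
Product: 4 [3,4-bis(methoxymethoxy)phenyl]boronic acid, via aryllithium 3 (not isolated)
Conditions: B(Oi-Pr)3, n-BuLi, THF, −78 °C (in situ quench); then 1 M HCl to pH 5, 0 °C
Reagents that add atoms: triisopropyl borate, CC(C)OB(OC(C)C)OC(C)C; water, O; n-butyllithium, [Li]CCCC (Li in 3 only)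
Why: Bromine–lithium exchange is faster than ortho-lithiation at −78 °C and the aryllithium is trapped at once by the borate (lithiation–borylation), mild hydrolysis leaving the MOM ethers intact.

Step 3
Reactants: 2 4-bromo-1,2-bis(methoxymethoxy)benzene
Product: 6 1-[6-bromo-2,3-bis(methoxymethoxy)phenyl]ethan-1-one, via aryllithium 5 (not isolated)
Conditions: LDA, THF, −78 °C; MeC(O)N(OMe)Me, −78 °C; AcOH quench at −78 °C
Reagents that add atoms: N-methoxy-N-methylacetamide, CC(=O)N(C)OC; lithium diisopropylamide, [Li]N(C(C)C)C(C)C (Li in 5 only)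
Why: Directed ortho-metalation removes the one proton flanked by the OMOM director and the acidifying Br (kept at −78 °C to avoid aryne formation), and the Weinreb amide stops at the ketone through its chelated tetrahedral adduct.

Step 4
Reactants: 6 1-[6-bromo-2,3-bis(methoxymethoxy)phenyl]ethan-1-one
Product: 8 5-bromo-8-(methoxymethoxy)-4H-chromen-4-one, via enaminone 7 (not isolated)
Conditions: Me2NCH(OMe)2, toluene, 100 °C; then 1 M HCl/THF, rt
Reagents that add atoms: N,N-dimethylformamide dimethyl acetal, COC(OC)N(C)C
Why: Condensation of the methyl ketone gives the enaminone, and dilute acid should cleave preferentially the MOM ether ortho to the carbonyl (chelation assistance), the freed phenol closing by 6-endo-trig addition–elimination with loss of dimethylamine (enaminone chromone synthesis).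

Step 5
Reactants: 8 5-bromo-8-(methoxymethoxy)-4H-chromen-4-one; 4 [3,4-bis(methoxymethoxy)phenyl]boronic acid
Product: 9 (2S)-5-bromo-2-[3,4-bis(methoxymethoxy)phenyl]-8-(methoxymethoxy)chroman-4-one
Conditions: Pd(OCOCF3)2 (cat.), (R)-t-BuPyOx (cat.), NH4PF6 (cat.), H2O, ClCH2CH2Cl, 60 °C
Reagents that add atoms: none
Why: Pd(II)/pyridine-oxazoline-catalysed enantioselective conjugate addition of an arylboronic acid to a chromone (transmetalation, face-selective carbopalladation of C2=C3, protonolysis) sets C2 (S) under ligand control, and phosphine-free Pd(II) should leave the C–Br bond alone.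

Step 6
Reactants: 9 (2S)-5-bromo-2-[3,4-bis(methoxymethoxy)phenyl]-8-(methoxymethoxy)chroman-4-one
Product: 11 (2R)-5-bromo-3-diazo-2-[3,4-bis(methoxymethoxy)phenyl]-8-(methoxymethoxy)chroman-4-one, via trifluoroacetyl ketone 10 (not isolated)
Conditions: LiHMDS, THF, −78 °C; CF3CO2CH2CF3, −78 °C; cold 1 M HCl wash; then MsN3, Et3N, H2O (1 equiv), MeCN, rt
Reagents that add atoms: methanesulfonyl azide, CS(=O)(=O)N=[N+]=[N-]; 2,2,2-trifluoroethyl trifluoroacetate, O=C(OCC(F)(F)F)C(F)(F)F (its CF3CO group is carried by 10 only)
Why: Detrifluoroacetylative diazo transfer: the kinetic enolate is C-acylated at −78 °C (cold, to suppress retro-oxa-Michael opening) and the activated 1,3-dicarbonyl takes N2 from MsN3 with loss of the trifluoroacetyl group; C2 is spatially unchanged (the descriptor becomes R only through priority change) and can no longer epimerise because C3 has no hydrogen.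

Step 7
Reactants: 12 (−)-shikimic acid
Product: 13 3,4-O-isopropylidene shikimic acid
Conditions: Me2C(OMe)2, acetone, CSA (cat.), rt
Reagents that add atoms: 2,2-dimethoxypropane, COC(C)(C)OC
Why: Acid-catalysed transketalisation closes the dioxolane only on the cis-3,4-diol, leaving the trans-disposed 5-OH free; the stereocentres come from the chiral pool.

Step 8
Reactants: 13 3,4-O-isopropylidene shikimic acid
Product: 14 tert-butyl 3,4-O-isopropylidene shikimate
Conditions: Cl3CC(=NH)Ot-Bu, CH2Cl2/cyclohexane, rt (no catalyst)
Reagents that add atoms: tert-butyl 2,2,2-trichloroacetimidate, CC(C)(C)OC(=N)C(Cl)(Cl)Cl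
Why: The carboxylic acid protonates the imidate and is tert-butylated through the ion pair, whereas the secondary alcohol is not etherified without a Lewis acid.

Step 9
Reactants: 11 (2R)-5-bromo-3-diazo-2-[3,4-bis(methoxymethoxy)phenyl]-8-(methoxymethoxy)chroman-4-one; 14 tert-butyl 3,4-O-isopropylidene shikimate
Product: 16 tert-butyl 5-O-{(2S,3R)-4-bromo-2-[3,4-bis(methoxymethoxy)phenyl]-7-(methoxymethoxy)-2,3-dihydrobenzofuran-3-carbonyl}-3,4-O-isopropylidene shikimate, via ketene 15 (not isolated)
Conditions: hν (blue LEDs, ca. 440 nm), 14 (3 equiv), toluene, 20 °C, Ar; then dark, rt until the ketene is consumed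
Reagents that add atoms: none
Why: Excitation of the diazo ketone, locked s-Z in the ring, expels N2 with concerted 1,2-shift of aryl carbon C4a from C4 to C3 (photochemical Wolff rearrangement, as in the ring contraction of 2-diazo-1-tetralones and related cyclic diazo ketones), giving ketene 15 with the former C4 exocyclic. The five-membered ring (O1, C2, C3, C3a, C7a) therefore arises by contraction of the six-membered pyranone through a 1,2-shift and not by a cyclisation, so no Baldwin-type closure is involved. The 5-OH of 14 adds to the ketene carbonyl in the ring plane to give an ester enol, and C3 is then protonated on the π face anti to the C2 aryl group, which places the ester cis to the aryl (kinetic, contra-thermodynamic 3R centre under substrate control by C2, itself untouched because no bond to it is broken). The step needs the Wolff shift to win over 1,2-H or 1,2-aryl shift from C2 to a free carbene and over O–H insertion, which the locked s-Z geometry and metal-free direct photolysis should secure. It also needs the cis ester to persist, which the neutral base-free medium secures, while 440 nm light excites only the diazo n–π* band and leaves the aryl bromide and the enoate alone. Br rather than the propenoate is carried at C4 so that the ketene cannot undergo 6π-electrocyclisation onto a peri alkene.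

Step 10
Reactants: 16 the bromo ester from step 9; 17 tert-butyl acrylate
Product: 18 tert-butyl 5-O-{(2S,3R)-4-[(E)-3-tert-butoxy-3-oxoprop-1-enyl]-2-[3,4-bis(methoxymethoxy)phenyl]-7-(methoxymethoxy)-2,3-dihydrobenzofuran-3-carbonyl}-3,4-O-isopropylidene shikimate
Conditions: Pd2(dba)3 (cat.), [(t-Bu)3PH]BF4 (cat.), Cy2NMe, 1,4-dioxane, rt
Reagents that add atoms: none
Why: Room-temperature Mizoroki–Heck reaction (oxidative addition to Pd/P(t-Bu)3, syn insertion, syn β-hydride elimination) gives the (E)-propenoate, and the hindered amine at rt should be too weak a base to epimerise C3 or open the ring.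

Step 11
Reactants: 18 the fully protected compound from step 10
Product: 19 target, 5-O-{(2S,3R)-4-[(E)-2-carboxyethenyl]-2-(3,4-dihydroxyphenyl)-7-hydroxy-2,3-dihydrobenzofuran-3-carbonyl}shikimic acid
Conditions: TFA/CH2Cl2/H2O (10:9:1), 1,3,5-trimethoxybenzene, 0 °C → rt
Reagents that add atoms: none
Why: One acidolysis should remove all six acid-labile groups (tert-butyl esters by alkyl–oxygen fission, the isopropylidene ketal by hydrolysis, the aryl MOM acetals via the methoxymethyl cation intercepted by water and scavenger), and with no base present the cis C3 centre and the 5-O-acyl position should be retained.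

**Compound list**

1 | 4-bromocatechol | Oc1ccc(Br)cc1O | starting material
2 | 4-bromo-1,2-bis(methoxymethoxy)benzene | COCOc1ccc(Br)cc1OCOC | intermediate
3 | 3,4-bis(methoxymethoxy)phenyllithium | [Li]c1ccc(OCOC)c(OCOC)c1 | intermediate (not isolated)
4 | [3,4-bis(methoxymethoxy)phenyl]boronic acid | OB(O)c1ccc(OCOC)c(OCOC)c1 | intermediate
5 | 6-bromo-2,3-bis(methoxymethoxy)phenyllithium | [Li]c1c(Br)ccc(OCOC)c1OCOC | intermediate (not isolated)
6 | 1-[6-bromo-2,3-bis(methoxymethoxy)phenyl]ethan-1-one | CC(=O)c1c(Br)ccc(OCOC)c1OCOC | intermediate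
7 | (E)-1-[6-bromo-2,3-bis(methoxymethoxy)phenyl]-3-(dimethylamino)prop-2-en-1-one | CN(C)/C=C/C(=O)c1c(Br)ccc(OCOC)c1OCOC | intermediate (not isolated)
8 | 5-bromo-8-(methoxymethoxy)-4H-chromen-4-one | O=c1ccoc2c(OCOC)ccc(Br)c12 | intermediate
9 | (2S)-5-bromo-2-[3,4-bis(methoxymethoxy)phenyl]-8-(methoxymethoxy)chroman-4-one | O=C1C[C@@H](c2ccc(OCOC)c(OCOC)c2)Oc2c(OCOC)ccc(Br)c12 | intermediate
10 | 3-trifluoroacetyl derivative of 9 (C2 as in 9; C3 enolised) | O=C1C(C(=O)C(F)(F)F)[C@@H](c2ccc(OCOC)c(OCOC)c2)Oc2c(OCOC)ccc(Br)c12 | intermediate (not isolated)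
11 | (2R)-5-bromo-3-diazo-2-[3,4-bis(methoxymethoxy)phenyl]-8-(methoxymethoxy)chroman-4-one | O=C1C(=[N+]=[N-])[C@@H](c2ccc(OCOC)c(OCOC)c2)Oc2c(OCOC)ccc(Br)c12 | intermediate
12 | (−)-shikimic acid | O[C@@H]1CC(C(=O)O)=C[C@@H](O)[C@H]1O | starting material
13 | 3,4-O-isopropylidene shikimic acid | O[C@@H]1CC(C(=O)O)=C[C@@H](O2)[C@H]1OC2(C)C | intermediate
14 | tert-butyl 3,4-O-isopropylidene shikimate (5-OH free) | O[C@@H]1CC(C(=O)OC(C)(C)C)=C[C@@H](O2)[C@H]1OC2(C)C | intermediate
15 | [4-bromo-2-[3,4-bis(methoxymethoxy)phenyl]-7-(methoxymethoxy)benzofuran-3(2H)-ylidene]methanone (ketene; C2 as in 11) | O=C=C1[C@@H](c2ccc(OCOC)c(OCOC)c2)Oc2c(OCOC)ccc(Br)c12 | intermediate (not isolated)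
16 | tert-butyl 5-O-{(2S,3R)-4-bromo-2-[3,4-bis(methoxymethoxy)phenyl]-7-(methoxymethoxy)-2,3-dihydrobenzofuran-3-carbonyl}-3,4-O-isopropylidene shikimate | Brc1ccc(OCOC)c2c1[C@@H](C(=O)O[C@@H]1CC(C(=O)OC(C)(C)C)=C[C@@H](O3)[C@H]1OC3(C)C)[C@@H](c1ccc(OCOC)c(OCOC)c1)O2 | intermediate
17 | tert-butyl acrylate | C=CC(=O)OC(C)(C)C | starting material
18 | tert-butyl 5-O-{(2S,3R)-4-[(E)-3-tert-butoxy-3-oxoprop-1-enyl]-2-[3,4-bis(methoxymethoxy)phenyl]-7-(methoxymethoxy)-2,3-dihydrobenzofuran-3-carbonyl}-3,4-O-isopropylidene shikimate | CC(C)(C)OC(=O)/C=C/c1ccc(OCOC)c2c1[C@@H](C(=O)O[C@@H]1CC(C(=O)OC(C)(C)C)=C[C@@H](O3)[C@H]1OC3(C)C)[C@@H](c1ccc(OCOC)c(OCOC)c1)O2 | intermediate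
19 | 5-O-{(2S,3R)-4-[(E)-2-carboxyethenyl]-2-(3,4-dihydroxyphenyl)-7-hydroxy-2,3-dihydrobenzofuran-3-carbonyl}shikimic acid | O=C(O)/C=C/c1ccc(O)c2c1[C@@H](C(=O)O[C@@H]1CC(C(=O)O)=C[C@@H](O)[C@H]1O)[C@@H](c1ccc(O)c(O)c1)O2 | target

**Totals**

Total step count: 11. Longest linear sequence: 8 steps (1 → 2 → 6 → 8 → 9 → 11 → 16 → 18 → 19).

**Steps most likely to fail**

1. Step 9. Capture of the hindered aryl(alkyl)ketene by a hindered secondary alcohol may be slow, so that ketene dimerisation or adventitious water competes, and enol protonation may show insufficient facial selectivity. Fallback, setting out from 11 and returning at 16: irradiation at ca. 440 nm in MeCN/H2O lets water, a small and fast nucleophile, capture ketene 15. The same protonation anti to the aryl group should give the cis acid (2S,3R)-4-bromo-2-[3,4-bis(methoxymethoxy)phenyl]-7-(methoxymethoxy)-2,3-dihydrobenzofuran-3-carboxylic acid F1. F1 is then esterified with 14 (DIC, cat. DMAP, CH2Cl2, 0 °C) to reach 16. Should the activated acid pass through the ketene, protonation converges on the same cis centre.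

2. Step 6. Reversible retro-oxa-Michael opening of the enolate or of the trifluoroacetyl diketonate would erode the C2 configuration, and the hindered C3 position may acylate sluggishly. Fallback, setting out from 9 and returning at 11: condensation with tert-butoxybis(dimethylamino)methane (toluene, 60 °C) gives the neutral enaminone, the (E)-3-[(dimethylamino)methylene] derivative of 9 F2. Diazo transfer to the enaminone with TsN3 (CH2Cl2, rt; cycloaddition–fragmentation with loss of the N-sulfonyl formamidine) then gives 11. No metal enolate or 1,3-diketonate is involved.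

3. Step 11. Acid-promoted ionisation of the benzylic C2–O1 bond next to the electron-rich aryl could epimerise C2 towards the trans series. Formaldehyde released from three MOM groups could alkylate the catechol, and 5-O to 4-O acyl migration may set in once the diol is free. Fallback, setting out from 18 and returning at 19: the MOM ethers are cleaved first with ZnBr2/n-PrSH (CH2Cl2, 0 °C, minutes), the methoxymethyl unit being captured as a thioether so that no formaldehyde arises. This gives the triphenol tert-butyl 5-O-{(2S,3R)-4-[(E)-3-tert-butoxy-3-oxoprop-1-enyl]-2-(3,4-dihydroxyphenyl)-7-hydroxy-2,3-dihydrobenzofuran-3-carbonyl}-3,4-O-isopropylidene shikimate F3. A brief treatment with TFA/CH2Cl2/H2O at 0 °C then removes the tert-butyl esters and the acetonide to give 19.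

**Further compounds**

F1 | step 9 | (2S,3R)-4-bromo-2-[3,4-bis(methoxymethoxy)phenyl]-7-(methoxymethoxy)-2,3-dihydrobenzofuran-3-carboxylic acid | Brc1ccc(OCOC)c2c1[C@@H](C(=O)O)[C@@H](c1ccc(OCOC)c(OCOC)c1)O2
F2 | step 6 | (E)-3-[(dimethylamino)methylene] derivative of 9 (C2 as in 9) | O=C1/C(=C/N(C)C)[C@@H](c2ccc(OCOC)c(OCOC)c2)Oc2c(OCOC)ccc(Br)c12
F3 | step 11 | tert-butyl 5-O-{(2S,3R)-4-[(E)-3-tert-butoxy-3-oxoprop-1-enyl]-2-(3,4-dihydroxyphenyl)-7-hydroxy-2,3-dihydrobenzofuran-3-carbonyl}-3,4-O-isopropylidene shikimate | CC(C)(C)OC(=O)/C=C/c1ccc(O)c2c1[C@@H](C(=O)O[C@@H]1CC(C(=O)OC(C)(C)C)=C[C@@H](O3)[C@H]1OC3(C)C)[C@@H](c1ccc(O)c(O)c1)O2
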